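At early times both mirror-image substrates meet the same partner and the same free catalyst. On the suspected steps, left-handed and right-handed product therefore grow in the ratio of the substrates times s, the selectivity factor, which is the ratio of the two rate constants at one temperature. At the start the substrates stand equal, so the share of left-handed product is s/(s + one). Toward the far end the share falls as the left-handed substrate thins, but the partner, charged at 1.20 equiv on the left-handed substrate and taken once per product, is the limiting reagent and ends the flask before both substrates are consumed, so the share stays above half. Integration joins the two ends: ln x = s ln y, with x and y the fractions of left-handed and right-handed substrate remaining. At one temperature partner and catalyst cancel from this relation, so there the share follows from s and from how far the flask got.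

| flask | left-handed substrate | right-handed substrate | partner | free catalyst | temperature | remark | time |
|---|---|---|---|---|---|---|---|
| beta | 1.5 M | 1.5 M | 1.2 equiv | 2.3 mol% | 65 °C | run made earlier |  |
| zeta | 1.5 M | 1.5 M | 1.2 equiv | 7.4 mol% | 90 °C | run made earlier |  |
| alder | 1.5 M | 1.5 M | 1.20 equiv | 9 mol% |  | at 110 °C until 25 h, from then on at 70 °C | 2.0 d |
| larch | 1.5 M | 1.5 M | 1.20 equiv | 3 mol% |  | at 70 °C throughout | 2.0 d |

| run | time / d | left-handed product / % | right-handed product / % | left-handed substrate / % |
|---|---|---|---|---|
| beta | 0.833 | 1.8 | 2.0 | 47.6 |
| beta | 1.25 | 4.5 | 3.5 | 44.6 |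
| beta | 1.67 | 4.0 | 2.6 | 46.5 |
| beta | 2.50 | 6.7 | 3.6 | 43.5 |
| beta | 4.00 | 6.8 | 3.6 | 41.1 |
| beta | 6.00 | 9.5 | 5.6 | 41.4 |
| beta | 10.0 | 11.5 | 7.0 | 38.1 |
| zeta | 0.167 | 6.7 | 4.6 | 44.5 |
| zeta | 0.417 | 12.9 | 6.8 | 38.3 |
| zeta | 0.625 | 16.7 | 4.5 | 33.7 |
| zeta | 1.04 | 16.2 | 9.2 | 33.7 |
| zeta | 1.67 | 20.7 | 8.5 | 32.4 |
| zeta | 2.50 | 19.1 | 10.4 | 31.3 |
| zeta | 3.00 | 21.9 | 8.6 | 29.2 |

(standard deviation of a reading: 1 percentage point)

* which of the two ends with the higher share of left-handed product in all that became left-handed product or right-handed product ("neither" if they lie within 2 percentage points) (alder / larch / neither)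
* share of left-handed product in all that became left-handed product or right-handed product, alder
* share of left-handed product in all that became left-handed product or right-handed product, larch

- free catalyst is single-handed; left-handed substrate and right-handed substrate are mirror images of each other, charged as a racemate, each of them at the stated concentration
- on the list of suspects stand: partner + free catalyst + left-handed substrate -> free catalyst + left-handed product; partner + free catalyst -> spent catalyst; partner + free catalyst + right-handed substrate -> free catalyst + right-handed product; partner <-> dormant form

The mean of the last three readings gives s = 1.79 in the beta run and 2.62 in the zeta run, a difference of 15.4 kJ mol⁻¹ in activation energy. Carried forward, this gives the selectivity factor at the hot stage of alder, s₁₁₀ = 3.42, and 1.94 at 70 °C.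

But alder cools at 25 h, and cold product would dilute the share. Zeta gained 5.2 percentage points of left-handed product after 0.625 d, less than the 16.7% before it, so alder's product is counted as hot. Alder's extent is unknown, so my own reckoning borrows zeta's plateau, x = 0.589, which gives a share of 74.1%. The extrapolation is noisy, but even zeta's own s gives 69.2%, still above 66.0%, the early-end share at 70 °C, which larch can only fall below.

The forecast names alder, with 74% for alder and 65% for larch: “Selectivity therefore rises with temperature”.

The flask gives alder, 70.3% against 66.0% for larch, so the forecast held.

    partner + free catalyst + left-handed substrate → free catalyst + left-handed product (k = 0.0140 L² mol⁻² min⁻¹, Ea = 72.0 kJ mol⁻¹)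
    partner + free catalyst → spent catalyst (k = 3.00 × 10⁻⁴ L mol⁻¹ min⁻¹, Ea = 108 kJ mol⁻¹)
    partner + free catalyst + right-handed substrate → free catalyst + right-handed product (k = 0.00480 L² mol⁻² min⁻¹, Ea = 62.0 kJ mol⁻¹)
    partner ⇌ dormant form (K = 4.80, k = 0.00640 min⁻¹, Ea = 109 kJ mol⁻¹, ΔH = −48.0 kJ mol⁻¹)
    (constants at 110 °C)

In alder at 110 °C, partner has a forward half-life of 0.075 d toward the dormant form, shorter than the 0.17 d through the step to left-handed product with the other charges held as if they never ran down, and at 1.04 d 6.09% of its charge stands free, while free catalyst is at 89.9% of the catalyst charged, the step to spent catalyst making no difference. Alder's remains, 52% and 80%, give s = 2.89, lower than 3.42, and the neighbour flask with 15 mol% of free catalyst, left with 43% and 75%, gives s = 2.89 and a share of 69.2%.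

The earlier runs and the new flask are calculated with made-up constants; noise was put on by code.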